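**Retrosynthetic overview**
1. Target 15 comes from the protected 3-arylcoumarin 14 by one acidic global deprotection (two MOM ethers, one aryl acetate).
2. The lactone ring of 14 (O1–C2 ester bond and C3=C4 bond) is disconnected by a Perkin–Oglialoro condensation into salicylaldehyde 11 (ring A, bought) and arylacetic acid 10 (ring B).
3. Acid 10 comes from alcohol 8 by oxidation; 8 comes from an aryllithium and ethylene oxide, whose two carbons become C3 and C2 of the coumarin.
4. Prenyl and the two-carbon arm are put on resorcinol bis-MOM ether by two successive directed ortho-metalations.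
5. Ring order: rings A and B are purchased benzene rings; the only ring formed is the pyranone ring (ring C), in step 5.

Assumption: the target has no stereocentre and its side-chain alkene carries two identical methyl groups, so it is achiral and no stereocontrol is needed.

**Route**

Step 1
Reactants: 1 resorcinol
Product: 2 1,3-bis(methoxymethoxy)benzene
Conditions: NaH (2.4 equiv), MOMCl (2.4 equiv), DMF, 0 °C → rt
Reagents that add atoms: chloromethyl methyl ether (MOMCl), COCCl
Why: Williamson-type O-alkylation of the bis-phenoxide installs MOM groups, which protect both phenols and act as directing groups for the two lithiations that follow.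

Step 2
Reactants: 2 1,3-bis(methoxymethoxy)benzene; 3 prenyl bromide
Product: 5 1,3-bis(methoxymethoxy)-2-(3-methylbut-2-en-1-yl)benzene, via [2,6-bis(methoxymethoxy)phenyl]lithium 4 (not isolated)
Conditions: n-BuLi (1.1 equiv), THF, 0 °C → rt; CuI (10 mol %), then 3, −78 °C → rt
Reagents that add atoms: none
Why: Directed ortho-metalation removes the most acidic ring proton, flanked by both OMOM groups, and copper-catalysed allylic substitution at the primary carbon of prenyl bromide gives the linear prenyl arene.

Step 3
Reactants: 5 1,3-bis(methoxymethoxy)-2-(3-methylbut-2-en-1-yl)benzene; 6 ethylene oxide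
Product: 8 2-[2,4-bis(methoxymethoxy)-3-(3-methylbut-2-en-1-yl)phenyl]ethan-1-ol, via [2,4-bis(methoxymethoxy)-3-(3-methylbut-2-en-1-yl)phenyl]lithium 7 (not isolated)
Conditions: n-BuLi (1.2 equiv), TMEDA, THF, −20 → 0 °C; then 6 (2.5 M in THF, 3 equiv), 0 °C → rt; then H2O
Reagents that add atoms: none
Why: A second directed ortho-metalation next to one OMOM (the two open ortho positions are equivalent by symmetry) gives an aryllithium that opens the epoxide by SN2 attack, adding the two-carbon arm.

Step 4
Reactants: 8 2-[2,4-bis(methoxymethoxy)-3-(3-methylbut-2-en-1-yl)phenyl]ethan-1-ol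
Product: 10 [2,4-bis(methoxymethoxy)-3-(3-methylbut-2-en-1-yl)phenyl]acetic acid, via [2,4-bis(methoxymethoxy)-3-(3-methylbut-2-en-1-yl)phenyl]acetaldehyde 9 (not isolated)
Conditions: TEMPO (20 mol %), PhI(OAc)2 (2.5 equiv), MeCN/H2O 1:1, rt
Reagents that add atoms: water, O
Why: Oxoammonium-mediated (TEMPO/PhI(OAc)2) oxidation takes the primary alcohol through the aldehyde hydrate to the acid under near-neutral conditions that leave the MOM acetals, the electron-rich ring and the trisubstituted alkene untouched.

Step 5
Reactants: 10 [2,4-bis(methoxymethoxy)-3-(3-methylbut-2-en-1-yl)phenyl]acetic acid; 11 2,4-dihydroxy-6-methoxybenzaldehyde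
Product: 14 3-[2,4-bis(methoxymethoxy)-3-(3-methylbut-2-en-1-yl)phenyl]-5-methoxy-2-oxo-2H-chromen-7-yl acetate, via mixed acetic arylacetic anhydride 12 (not isolated), via O-arylacetyl salicylaldehyde ester 13 (not isolated)
Conditions: Ac2O (6 equiv), Et3N (4 equiv), 110 °C, 8 h, N2
Reagents that add atoms: acetic anhydride, CC(=O)OC(C)=O
Why: In this Perkin–Oglialoro condensation the mixed anhydride acylates the 2-OH, and intramolecular aldol (Knoevenagel) condensation with dehydration closes the pyranone ring; the 7-OH is acetylated in the same pot and the amine buffer keeps the MOM ethers intact.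

Step 6
Reactants: 14 3-[2,4-bis(methoxymethoxy)-3-(3-methylbut-2-en-1-yl)phenyl]-5-methoxy-2-oxo-2H-chromen-7-yl acetate
Product: 15 3-[2,4-dihydroxy-3-(3-methylbut-2-en-1-yl)phenyl]-7-hydroxy-5-methoxy-2H-chromen-2-one
Conditions: conc. HCl (5 equiv), MeOH, 45 °C, monitored and stopped at full conversion
Reagents that add atoms: none
Why: Acid-catalysed acetal solvolysis removes both MOM groups and acid-catalysed transesterification with methanol removes the aryl acetate, while the aryl methyl ether and the lactone are stable and the mild temperature limits cyclisation of the prenyl group onto a neighbouring phenol.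

**Compound list**

1 | resorcinol (benzene-1,3-diol) | Oc1cccc(O)c1 | starting material
2 | 1,3-bis(methoxymethoxy)benzene | COCOc1cccc(OCOC)c1 | intermediate
3 | prenyl bromide (1-bromo-3-methylbut-2-ene) | CC(C)=CCBr | starting material
4 | [2,6-bis(methoxymethoxy)phenyl]lithium | [Li]c1c(OCOC)cccc1OCOC | intermediate (not isolated)
5 | 1,3-bis(methoxymethoxy)-2-(3-methylbut-2-en-1-yl)benzene | COCOc1cccc(OCOC)c1CC=C(C)C | intermediate
6 | ethylene oxide (oxirane) | C1CO1 | starting material
7 | [2,4-bis(methoxymethoxy)-3-(3-methylbut-2-en-1-yl)phenyl]lithium | [Li]c1ccc(OCOC)c(CC=C(C)C)c1OCOC | intermediate (not isolated)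
8 | 2-[2,4-bis(methoxymethoxy)-3-(3-methylbut-2-en-1-yl)phenyl]ethan-1-ol | COCOc1ccc(CCO)c(OCOC)c1CC=C(C)C | intermediate
9 | [2,4-bis(methoxymethoxy)-3-(3-methylbut-2-en-1-yl)phenyl]acetaldehyde | COCOc1ccc(CC=O)c(OCOC)c1CC=C(C)C | intermediate (not isolated)
10 | [2,4-bis(methoxymethoxy)-3-(3-methylbut-2-en-1-yl)phenyl]acetic acid | COCOc1ccc(CC(=O)O)c(OCOC)c1CC=C(C)C | intermediate
11 | 2,4-dihydroxy-6-methoxybenzaldehyde | COc1cc(O)cc(O)c1C=O | starting material
12 | acetic [2,4-bis(methoxymethoxy)-3-(3-methylbut-2-en-1-yl)phenyl]acetic anhydride | COCOc1ccc(CC(=O)OC(C)=O)c(OCOC)c1CC=C(C)C | intermediate (not isolated)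
13 | 5-(acetyloxy)-2-formyl-3-methoxyphenyl [2,4-bis(methoxymethoxy)-3-(3-methylbut-2-en-1-yl)phenyl]acetate | COc1cc(OC(C)=O)cc(OC(=O)Cc2ccc(OCOC)c(CC=C(C)C)c2OCOC)c1C=O | intermediate (not isolated)
14 | 3-[2,4-bis(methoxymethoxy)-3-(3-methylbut-2-en-1-yl)phenyl]-5-methoxy-2-oxo-2H-chromen-7-yl acetate | COc1cc(OC(C)=O)cc2oc(=O)c(-c3ccc(OCOC)c(CC=C(C)C)c3OCOC)cc12 | intermediate
15 | 3-[2,4-dihydroxy-3-(3-methylbut-2-en-1-yl)phenyl]-7-hydroxy-5-methoxy-2H-chromen-2-one | COc1cc(O)cc2oc(=O)c(-c3ccc(O)c(CC=C(C)C)c3O)cc12 | target

**Totals**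

Total step count: 6. Longest linear sequence: 6 steps (1 → 2 → 5 → 8 → 10 → 14 → 15); aldehyde 11 enters at step 5.

**Three steps most likely to fail, each with a fallback**

Step 3 is the first risk: the benzylic and allylic CH2 of the prenyl group sits between two OMOM groups and could be deprotonated instead of the ring position. The fallback sets out from 5 and fixes the site of lithiation with a halogen. NBS in MeCN at 0 °C brominates the ring para to one OMOM (the two such positions are equivalent) and gives 1-bromo-2,4-bis(methoxymethoxy)-3-(3-methylbut-2-en-1-yl)benzene F1. Bromine–lithium exchange with n-BuLi (1.05 equiv) in THF at −78 °C is faster than any deprotonation and gives aryllithium 7 regiospecifically. Addition of ethylene oxide 6 as in step 3 then gives 8, where the fallback comes back to the route.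

Step 5 is the second risk: the aldehyde is electron-rich, the acid is ortho-substituted, and the MOM ethers must survive hot acetic anhydride. The fallback sets out from 11 and replaces the one-pot anhydride condensation by a staged acylation and ring closure at room temperature. Acetylation of the non-chelated 4-OH (Ac2O 1.0 equiv, Et3N, CH2Cl2, 0 °C) gives 4-formyl-3-hydroxy-5-methoxyphenyl acetate F2. Carbodiimide esterification of its remaining phenol with acid 10 (EDC·HCl, DMAP, CH2Cl2, rt) gives ester 13, now isolated. DBU in MeCN at rt closes 13 by intramolecular Knoevenagel condensation to 14, where the fallback comes back to the route.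

Step 6 is the third risk: protic acid can cyclise the prenyl group onto the 2'- or 4'-hydroxyl to give a chroman. The fallback sets out from 14 and avoids Brønsted acid altogether. K2CO3 in MeOH at 0 °C removes the acetate and gives 3-[2,4-bis(methoxymethoxy)-3-(3-methylbut-2-en-1-yl)phenyl]-7-hydroxy-5-methoxy-2H-chromen-2-one F3. ZnBr2 with n-PrSH in CH2Cl2 at 0 °C for a few minutes then cleaves both MOM ethers by Lewis-acid activation and thiol capture of the methoxymethyl group. This gives 15, where the fallback comes back to the route.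

**Further compounds**

F1 | step 3 | 1-bromo-2,4-bis(methoxymethoxy)-3-(3-methylbut-2-en-1-yl)benzene | COCOc1ccc(Br)c(OCOC)c1CC=C(C)C
F2 | step 5 | 4-formyl-3-hydroxy-5-methoxyphenyl acetate | COc1cc(OC(C)=O)cc(O)c1C=O
F3 | step 6 | 3-[2,4-bis(methoxymethoxy)-3-(3-methylbut-2-en-1-yl)phenyl]-7-hydroxy-5-methoxy-2H-chromen-2-one | COc1cc(O)cc2oc(=O)c(-c3ccc(OCOC)c(CC=C(C)C)c3OCOC)cc12
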